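**Plan**
- Retrosynthesis: the oxirane bond C1–C10, which is also a bond of the ten-membered ring, is cut first. C10 (fully substituted, carrying the methyl and O) is a latent methyl ketone and C1 (the oxirane CH next to the C2 methylene) a latent sulfonium ylide carbon. Then C7–C8 (allylchromium addition of a 3-(bromomethyl)butenolide to a C8 aldehyde), C6–C7 (propiolate alkynylation of a Z-enal) and C3–C4 (alkenyl Grignard plus Weinreb amide) are cut.
- Forward: Z-iodoalkene (C4=C5) → C1–C6 chain → butenolide ring (C6–O–C12) → α-methylene lactone carrying C8–C10 → ten-membered carbocycle and oxirane closed together in the last C–C bond formation → desilylation.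
- Stereochemistry: 4Z from trans-hydroalumination/iodination; C3 by CBS reduction; C6 by catalyst-controlled alkynylation; C7 anti to the C6 substituent; C8 through a chair transition state, then Mitsunobu inversion when the methacrylate is attached; C1 and C10 in the ring-closing epoxidation.
- Enabling feature: the Z C4=C5 olefin and the trans-fused γ-lactone (C6, C7, C11, C12, O) fold the 1,10-seco chain so that C1 and C10 can meet.

Key step: step 18

Remark: carbons are called C1–C15 by germacrane numbering of the target (C1/C10 oxirane, C14 methyl on C10, C15 hydroxymethyl on C4, lactone C6–O–C12(=O)–C11(=C13)–C7); open-chain precursors are named as 1,10-secogermacranes.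

**Route**

Step 1
Reactants: 1 4-{[tert-butyl(dimethyl)silyl]oxy}but-2-yn-1-ol
Product: 3 (2Z)-4-{[tert-butyl(dimethyl)silyl]oxy}-3-iodobut-2-en-1-ol, via cyclic alkenylaluminate 2 (not isolated)
Conditions: NaAlH2(OCH2CH2OCH3)2, THF, 0 °C to rt; then I2, −78 °C
Reagents that add atoms: iodine, II
Why: Hydroxyl-directed trans-hydroalumination of the propargylic alcohol puts aluminium on the distal carbon (C4) anti to the hydride on C5, and iodinolysis with retention should give the Z-iodoalkene in which iodine (the place of the later C3 substituent) is cis to C6, fixing the 4Z geometry.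

Step 2
Reactants: 3 (2Z)-4-{[tert-butyl(dimethyl)silyl]oxy}-3-iodobut-2-en-1-ol
Product: 4 (2Z)-4-{[tert-butyl(dimethyl)silyl]oxy}-3-iodo-1-[(triethylsilyl)oxy]but-2-ene
Conditions: Et3SiCl, imidazole, CH2Cl2, 0 °C
Reagents that add atoms: chlorotriethylsilane, CC[Si](Cl)(CC)CC
Why: Routine silylation of the primary alcohol, the triethylsilyl ether being chosen because it can later be oxidised directly to the aldehyde beside the tert-butyldimethylsilyl ether.

Step 3
Reactants: 5 4-methoxybenzyl alcohol; 6 N-methoxy-N-methylprop-2-enamide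
Product: 7 N-methoxy-3-[(4-methoxybenzyl)oxy]-N-methylpropanamide
Conditions: KOt-Bu (cat.), THF, 0 °C to rt
Reagents that add atoms: none
Why: Alkoxide-catalysed oxa-Michael addition of the benzylic alcohol to the acrylamide should give the β-alkoxy Weinreb amide (C1–C3) in one step.

Step 4
Reactants: 4 (2Z)-4-{[tert-butyl(dimethyl)silyl]oxy}-3-iodo-1-[(triethylsilyl)oxy]but-2-ene; 7 N-methoxy-3-[(4-methoxybenzyl)oxy]-N-methylpropanamide
Product: 9 (4Z)-4-{[tert-butyl(dimethyl)silyl]oxymethyl}-1-[(4-methoxybenzyl)oxy]-6-[(triethylsilyl)oxy]hex-4-en-3-one, via alkenylmagnesium chloride 8 (not isolated)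
Conditions: i-PrMgCl·LiCl, THF, −20 °C; then 7, −20 to 0 °C; aq. NH4Cl
Reagents that add atoms: none
Why: Iodine–magnesium exchange gives a configurationally stable alkenyl Grignard reagent (magnesium instead of lithium avoids 1,4 O→C silyl migration from the cis CH2OSiEt3 group), and its acylation by the Weinreb amide stops at the ketone through the chelated tetrahedral intermediate.

Step 5
Reactants: 9 (4Z)-4-{[tert-butyl(dimethyl)silyl]oxymethyl}-1-[(4-methoxybenzyl)oxy]-6-[(triethylsilyl)oxy]hex-4-en-3-one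
Product: 10 (3S,4Z)-4-{[tert-butyl(dimethyl)silyl]oxymethyl}-1-[(4-methoxybenzyl)oxy]-6-[(triethylsilyl)oxy]hex-4-en-3-ol
Conditions: (R)-1-methyl-3,3-diphenyltetrahydro-1H,3H-pyrrolo[1,2-c][1,3,2]oxazaborole (cat.), catecholborane, toluene, −78 °C
Reagents that add atoms: none
Why: Corey–Bakshi–Shibata reduction in which the α-branched alkenyl group acts as the large substituent, so the (R)-oxazaborolidine should deliver hydride to give the 3S allylic alcohol by 1,2-reduction.

Step 6
Reactants: 10 (3S,4Z)-4-{[tert-butyl(dimethyl)silyl]oxymethyl}-1-[(4-methoxybenzyl)oxy]-6-[(triethylsilyl)oxy]hex-4-en-3-ol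
Product: 11 (3S,4Z)-4-{[tert-butyl(dimethyl)silyl]oxymethyl}-1-[(4-methoxybenzyl)oxy]-6-[(triethylsilyl)oxy]hex-4-en-3-yl acetate
Conditions: Ac2O, Et3N, DMAP (cat.), CH2Cl2, 0 °C to rt
Reagents that add atoms: acetic anhydride, CC(=O)OC(C)=O
Why: DMAP-catalysed acetylation of the only free hydroxyl installs the C3 acetate of the target early.

Step 7
Reactants: 11 (3S,4Z)-4-{[tert-butyl(dimethyl)silyl]oxymethyl}-1-[(4-methoxybenzyl)oxy]-6-[(triethylsilyl)oxy]hex-4-en-3-yl acetate
Product: 12 (2Z,4S)-4-acetoxy-3-{[tert-butyl(dimethyl)silyl]oxymethyl}-6-[(4-methoxybenzyl)oxy]hex-2-enal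
Conditions: (COCl)2, DMSO, CH2Cl2, −78 to −30 °C; Et3N, −78 °C to rt
Reagents that add atoms: none
Why: Swern conditions oxidise a primary triethylsilyl ether directly to the aldehyde, while the tert-butyldimethylsilyl ether, the acetate and the Z-olefin should be left untouched.

Step 8
Reactants: 12 (2Z,4S)-4-acetoxy-3-{[tert-butyl(dimethyl)silyl]oxymethyl}-6-[(4-methoxybenzyl)oxy]hex-2-enal; 13 methyl prop-2-ynoate
Product: 15 methyl (4R,5Z,7S)-7-acetoxy-6-{[tert-butyl(dimethyl)silyl]oxymethyl}-4-hydroxy-9-[(4-methoxybenzyl)oxy]non-5-en-2-ynoate, via methylzinc alkynylide 14 (not isolated)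
Conditions: ZnMe2, (S,S)-ProPhenol (cat.), toluene, 0 °C
Reagents that add atoms: none
Why: Zinc–ProPhenol-catalysed asymmetric alkynylation of the enal, in which the (S,S)-ligand is expected to direct the alkynylzinc to the Si face and so set C6 (R) under catalyst control, independent of the remote C3 centre.

Step 9
Reactants: 15 methyl (4R,5Z,7S)-7-acetoxy-6-{[tert-butyl(dimethyl)silyl]oxymethyl}-4-hydroxy-9-[(4-methoxybenzyl)oxy]non-5-en-2-ynoate
Product: 17 (5S)-5-[(1Z,3S)-3-acetoxy-2-{[tert-butyl(dimethyl)silyl]oxymethyl}-5-[(4-methoxybenzyl)oxy]pent-1-en-1-yl]furan-2(5H)-one, via (Z)-hydroxy enoate 16 (not isolated)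
Conditions: H2 (1 atm), Pd/CaCO3 poisoned with Pb(OAc)2, quinoline, EtOAc, rt; then PPTS (cat.), CH2Cl2
Reagents that add atoms: none
Why: Cis-selective semihydrogenation of the ynoate gives the Z γ-hydroxy enoate, which should lactonise to the butenolide without touching C6 (the descriptor changes only through CIP priorities).

Step 10
Reactants: 17 (5S)-5-[(1Z,3S)-3-acetoxy-2-{[tert-butyl(dimethyl)silyl]oxymethyl}-5-[(4-methoxybenzyl)oxy]pent-1-en-1-yl]furan-2(5H)-one
Product: 18 (5R)-5-[(1Z,3S)-3-acetoxy-2-{[tert-butyl(dimethyl)silyl]oxymethyl}-5-[(4-methoxybenzyl)oxy]pent-1-en-1-yl]-3-(hydroxymethyl)furan-2(5H)-one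
Conditions: aq. CH2O, DMAP, THF/H2O, rt
Reagents that add atoms: formaldehyde, C=O
Why: Morita–Baylis–Hillman hydroxymethylation, in which reversible conjugate addition of DMAP at C7 gives the lactone enolate that adds to formaldehyde at C11 and then expels the amine, bringing in C13.

Step 11
Reactants: 18 (5R)-5-[(1Z,3S)-3-acetoxy-2-{[tert-butyl(dimethyl)silyl]oxymethyl}-5-[(4-methoxybenzyl)oxy]pent-1-en-1-yl]-3-(hydroxymethyl)furan-2(5H)-one
Product: 19 (5R)-3-(bromomethyl)-5-[(1Z,3S)-3-acetoxy-2-{[tert-butyl(dimethyl)silyl]oxymethyl}-5-[(4-methoxybenzyl)oxy]pent-1-en-1-yl]furan-2(5H)-one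
Conditions: CBr4, PPh3, CH2Cl2, 0 °C
Reagents that add atoms: carbon tetrabromide, BrC(Br)(Br)Br
Why: The Appel reaction should convert the primary allylic alcohol into the bromide under neutral conditions that spare the acetate and the silyl ether.

Step 12
Reactants: 20 ethyl 2-(2-methyl-1,3-dioxolan-2-yl)acetate
Product: 21 (2-methyl-1,3-dioxolan-2-yl)acetaldehyde
Conditions: i-Bu2AlH, CH2Cl2, −78 °C; aq. potassium sodium tartrate
Reagents that add atoms: none
Why: Half-reduction of the ester at low temperature through the stable aluminium hemiacetal should give the C8 aldehyde with the C10 ketone kept as its dioxolane.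

Step 13
Reactants: 19 (5R)-3-(bromomethyl)-5-[(1Z,3S)-3-acetoxy-2-{[tert-butyl(dimethyl)silyl]oxymethyl}-5-[(4-methoxybenzyl)oxy]pent-1-en-1-yl]furan-2(5H)-one; 21 (2-methyl-1,3-dioxolan-2-yl)acetaldehyde
Product: 23 (3S,4Z,6R,7R,8S)-3-acetoxy-15-(tert-butyldimethylsilyloxy)-10,10-(ethylenedioxy)-8-hydroxy-1-(4-methoxybenzyloxy)-1,10-secogermacra-4,11(13)-dien-12,6-olide, via allylchromium dichloride 22 (not isolated)
Conditions: CrCl2, THF, 0 °C to rt
Reagents that add atoms: none
Why: Nozaki–Hiyama allylation, in which the allylchromium reagent should add through C7 in a closed chair transition state on the butenolide face anti to the C6 substituent (6,7-trans) with the aldehyde residue equatorial (7,8-anti, hence 8S), creating the α-methylene lactone directly.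

Step 14
Reactants: 23 (3S,4Z,6R,7R,8S)-3-acetoxy-15-(tert-butyldimethylsilyloxy)-10,10-(ethylenedioxy)-8-hydroxy-1-(4-methoxybenzyloxy)-1,10-secogermacra-4,11(13)-dien-12,6-olide
Product: 24 (3S,4Z,6R,7R,8R)-3-acetoxy-15-(tert-butyldimethylsilyloxy)-10,10-(ethylenedioxy)-8-(methacryloyloxy)-1-(4-methoxybenzyloxy)-1,10-secogermacra-4,11(13)-dien-12,6-olide
Conditions: PPh3, diisopropyl azodicarboxylate, methacrylic acid, toluene, 0 °C to rt
Reagents that add atoms: methacrylic acid, CC(=C)C(=O)O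
Why: Mitsunobu esterification proceeds by SN2 displacement of the alkoxyphosphonium ion by the carboxylate, so the methacrylate should be attached with inversion to give the required 8R configuration.

Step 15
Reactants: 24 (3S,4Z,6R,7R,8R)-3-acetoxy-15-(tert-butyldimethylsilyloxy)-10,10-(ethylenedioxy)-8-(methacryloyloxy)-1-(4-methoxybenzyloxy)-1,10-secogermacra-4,11(13)-dien-12,6-olide
Product: 25 (3S,4Z,6R,7R,8R)-3-acetoxy-15-(tert-butyldimethylsilyloxy)-8-(methacryloyloxy)-1-(4-methoxybenzyloxy)-10-oxo-1,10-secogermacra-4,11(13)-dien-12,6-olide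
Conditions: PPTS (cat.), acetone/H2O, 45 °C
Reagents that add atoms: water, O
Why: Mild acid-catalysed hydrolysis of the dioxolane should unmask the C10 methyl ketone while the silyl ether, the 4-methoxybenzyl ether and the esters persist.

Step 16
Reactants: 25 (3S,4Z,6R,7R,8R)-3-acetoxy-15-(tert-butyldimethylsilyloxy)-8-(methacryloyloxy)-1-(4-methoxybenzyloxy)-10-oxo-1,10-secogermacra-4,11(13)-dien-12,6-olide
Product: 26 (3S,4Z,6R,7R,8R)-3-acetoxy-15-(tert-butyldimethylsilyloxy)-1-hydroxy-8-(methacryloyloxy)-10-oxo-1,10-secogermacra-4,11(13)-dien-12,6-olide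
Conditions: DDQ, CH2Cl2/pH 7 buffer, 0 °C
Reagents that add atoms: none
Why: Oxidative cleavage of the 4-methoxybenzyl ether by DDQ (hydride abstraction, then hydrolysis of the oxocarbenium ion) should free the C1 hydroxyl selectively under buffered conditions.

Step 17
Reactants: 26 (3S,4Z,6R,7R,8R)-3-acetoxy-15-(tert-butyldimethylsilyloxy)-1-hydroxy-8-(methacryloyloxy)-10-oxo-1,10-secogermacra-4,11(13)-dien-12,6-olide
Product: 28 [(3S,4Z,6R,7R,8R)-3-acetoxy-15-(tert-butyldimethylsilyloxy)-8-(methacryloyloxy)-10-oxo-1,10-secogermacra-4,11(13)-dien-12,6-olid-1-yl]diphenylsulfonium trifluoromethanesulfonate, via primary triflate 27 (not isolated)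
Conditions: Tf2O, 2,6-di-tert-butyl-4-methylpyridine, CH2Cl2, −78 °C; then Ph2S (excess), −78 to 0 °C
Reagents that add atoms: trifluoromethanesulfonic anhydride, O=S(=O)(OS(=O)(=O)C(F)(F)F)C(F)(F)F; diphenyl sulfide, c1ccc(Sc2ccccc2)cc1
Why: The primary triflate formed with a hindered, non-nucleophilic base is displaced in an SN2 reaction by diphenyl sulfide, giving an alkyldiphenylsulfonium salt whose only α-C–H bonds are those of C1.

Step 18
Reactants: 28 [(3S,4Z,6R,7R,8R)-3-acetoxy-15-(tert-butyldimethylsilyloxy)-8-(methacryloyloxy)-10-oxo-1,10-secogermacra-4,11(13)-dien-12,6-olid-1-yl]diphenylsulfonium trifluoromethanesulfonate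
Product: 31 (1R,3S,4Z,6R,7R,8R,10R)-3-acetoxy-15-(tert-butyldimethylsilyloxy)-1,10-epoxy-8-(methacryloyloxy)germacra-4,11(13)-dien-12,6-olide, via sulfonium ylide 29 (not isolated), via (1S,10R)-betaine 30 (not isolated)
Conditions: KN(SiMe3)2 (1.05 equiv), THF (0.001 M), −78 to −20 °C
Reagents that add atoms: none
Why: Proposed new method: KN(SiMe3)2 removes a proton from C1, the only carbon α to sulfur that bears hydrogen and by far the most acidic C–H in the molecule, the non-stabilised ylide adds irreversibly to the C10 methyl ketone, and the C10 alkoxide of the betaine then displaces diphenyl sulfide from C1 with inversion, so that the C1–C10 bond, the oxirane and the ten-membered carbocycle arise in one operation. The closest known reactions are the Corey–Chaykovsky epoxidation of ketones with alkyl(diphenyl)sulfonium ylides and the intramolecular sulfonium ylide–ketone epoxide annulations that close five- to seven-membered rings; the extension to a ten-membered ring is the new element. The carbocycle closes in a 10-exo-trig addition to the carbonyl group and the oxirane in a 3-exo-tet substitution. C10 (R) should result from attack on the Si face of the ketone, the face exposed when the chain folds around the Z C4=C5 bond and the trans-fused lactone with the C8 ester pseudo-equatorial and the methyl group outside the ring, and C1 (R after the inverting closure) from the betaine in which C2 and C9 are anti, the peripheral arrangement that lets O− and S+ become antiperiplanar. The step needs 1,2-addition to the ketone in preference to conjugate addition to the two acrylate units or displacement of the allylic acetate, and cyclisation in preference to oligomerisation; kinetic carbonyl addition of a non-stabilised ylide at low temperature, high dilution, a single equivalent of base (no enolisation of the β-acyloxy ketone) and the two turn elements of the chain are relied on for this.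

Step 19
Reactants: 31 (1R,3S,4Z,6R,7R,8R,10R)-3-acetoxy-15-(tert-butyldimethylsilyloxy)-1,10-epoxy-8-(methacryloyloxy)germacra-4,11(13)-dien-12,6-olide
Product: 32 (1R,3S,4Z,6R,7R,8R,10R)-3-acetoxy-1,10-epoxy-15-hydroxy-8-(methacryloyloxy)germacra-4,11(13)-dien-12,6-olide
Conditions: HF·pyridine, pyridine, THF, 0 °C
Reagents that add atoms: none
Why: Buffered fluoride cleavage of the primary allylic silyl ether should leave the oxirane, the α-methylene lactone and both esters intact and give the target.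

**Compound list**

1 | 4-{[tert-butyl(dimethyl)silyl]oxy}but-2-yn-1-ol | OCC#CCO[Si](C)(C)C(C)(C)C | starting material
2 | sodium cyclic alkenylaluminate (Al on C4, alkoxide O on Al, two 2-methoxyethoxy ligands) | [Na+].COCCO[Al-]1(OCCOC)OCC=C1CO[Si](C)(C)C(C)(C)C | intermediate
3 | (2Z)-4-{[tert-butyl(dimethyl)silyl]oxy}-3-iodobut-2-en-1-ol | OC/C=C(\I)CO[Si](C)(C)C(C)(C)C | intermediate
4 | (2Z)-4-{[tert-butyl(dimethyl)silyl]oxy}-3-iodo-1-[(triethylsilyl)oxy]but-2-ene | CC[Si](CC)(CC)OC/C=C(\I)CO[Si](C)(C)C(C)(C)C | intermediate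
5 | 4-methoxybenzyl alcohol | COc1ccc(CO)cc1 | starting material
6 | N-methoxy-N-methylprop-2-enamide | C=CC(=O)N(C)OC | starting material
7 | N-methoxy-3-[(4-methoxybenzyl)oxy]-N-methylpropanamide | COc1ccc(COCCC(=O)N(C)OC)cc1 | intermediate
8 | (Z)-[1-(tert-butyldimethylsilyloxy)-4-(triethylsilyloxy)but-2-en-2-yl]magnesium chloride | CC[Si](CC)(CC)OC/C=C(\[Mg]Cl)CO[Si](C)(C)C(C)(C)C | intermediate
9 | (4Z)-4-{[tert-butyl(dimethyl)silyl]oxymethyl}-1-[(4-methoxybenzyl)oxy]-6-[(triethylsilyl)oxy]hex-4-en-3-one | COc1ccc(COCCC(=O)/C(CO[Si](C)(C)C(C)(C)C)=C\CO[Si](CC)(CC)CC)cc1 | intermediate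
10 | (3S,4Z)-4-{[tert-butyl(dimethyl)silyl]oxymethyl}-1-[(4-methoxybenzyl)oxy]-6-[(triethylsilyl)oxy]hex-4-en-3-ol | COc1ccc(COCC[C@H](O)/C(CO[Si](C)(C)C(C)(C)C)=C\CO[Si](CC)(CC)CC)cc1 | intermediate
11 | (3S,4Z)-4-{[tert-butyl(dimethyl)silyl]oxymethyl}-1-[(4-methoxybenzyl)oxy]-6-[(triethylsilyl)oxy]hex-4-en-3-yl acetate | COc1ccc(COCC[C@H](OC(C)=O)/C(CO[Si](C)(C)C(C)(C)C)=C\CO[Si](CC)(CC)CC)cc1 | intermediate
12 | (2Z,4S)-4-acetoxy-3-{[tert-butyl(dimethyl)silyl]oxymethyl}-6-[(4-methoxybenzyl)oxy]hex-2-enal | COc1ccc(COCC[C@H](OC(C)=O)/C(CO[Si](C)(C)C(C)(C)C)=C\C=O)cc1 | intermediate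
13 | methyl prop-2-ynoate | C#CC(=O)OC | starting material
14 | methyl 3-(methylzincio)prop-2-ynoate | C[Zn]C#CC(=O)OC | intermediate
15 | methyl (4R,5Z,7S)-7-acetoxy-6-{[tert-butyl(dimethyl)silyl]oxymethyl}-4-hydroxy-9-[(4-methoxybenzyl)oxy]non-5-en-2-ynoate | COc1ccc(COCC[C@H](OC(C)=O)/C(CO[Si](C)(C)C(C)(C)C)=C\[C@@H](O)C#CC(=O)OC)cc1 | intermediate
16 | methyl (2Z,4S,5Z,7S)-7-acetoxy-6-{[tert-butyl(dimethyl)silyl]oxymethyl}-4-hydroxy-9-[(4-methoxybenzyl)oxy]nona-2,5-dienoate | COc1ccc(COCC[C@H](OC(C)=O)/C(CO[Si](C)(C)C(C)(C)C)=C\[C@@H](O)/C=C\C(=O)OC)cc1 | intermediate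
17 | (5S)-5-[(1Z,3S)-3-acetoxy-2-{[tert-butyl(dimethyl)silyl]oxymethyl}-5-[(4-methoxybenzyl)oxy]pent-1-en-1-yl]furan-2(5H)-one | COc1ccc(COCC[C@H](OC(C)=O)/C(CO[Si](C)(C)C(C)(C)C)=C\[C@H]2OC(=O)C=C2)cc1 | intermediate
18 | (5R)-5-[(1Z,3S)-3-acetoxy-2-{[tert-butyl(dimethyl)silyl]oxymethyl}-5-[(4-methoxybenzyl)oxy]pent-1-en-1-yl]-3-(hydroxymethyl)furan-2(5H)-one | COc1ccc(COCC[C@H](OC(C)=O)/C(CO[Si](C)(C)C(C)(C)C)=C\[C@H]2OC(=O)C(CO)=C2)cc1 | intermediate
19 | (5R)-3-(bromomethyl)-5-[(1Z,3S)-3-acetoxy-2-{[tert-butyl(dimethyl)silyl]oxymethyl}-5-[(4-methoxybenzyl)oxy]pent-1-en-1-yl]furan-2(5H)-one | COc1ccc(COCC[C@H](OC(C)=O)/C(CO[Si](C)(C)C(C)(C)C)=C\[C@H]2OC(=O)C(CBr)=C2)cc1 | intermediate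
20 | ethyl 2-(2-methyl-1,3-dioxolan-2-yl)acetate | CCOC(=O)CC1(C)OCCO1 | starting material
21 | (2-methyl-1,3-dioxolan-2-yl)acetaldehyde | O=CCC1(C)OCCO1 | intermediate
22 | allylchromium dichloride of 19 (trivalent chromium on C13) | COc1ccc(COCC[C@H](OC(C)=O)/C(CO[Si](C)(C)C(C)(C)C)=C\[C@H]2OC(=O)C(C[Cr](Cl)Cl)=C2)cc1 | intermediate
23 | (3S,4Z,6R,7R,8S)-3-acetoxy-15-(tert-butyldimethylsilyloxy)-10,10-(ethylenedioxy)-8-hydroxy-1-(4-methoxybenzyloxy)-1,10-secogermacra-4,11(13)-dien-12,6-olide | COc1ccc(COCC[C@H](OC(C)=O)/C(CO[Si](C)(C)C(C)(C)C)=C\[C@H]2OC(=O)C(=C)[C@@H]2[C@@H](O)CC2(C)OCCO2)cc1 | intermediate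
24 | (3S,4Z,6R,7R,8R)-3-acetoxy-15-(tert-butyldimethylsilyloxy)-10,10-(ethylenedioxy)-8-(methacryloyloxy)-1-(4-methoxybenzyloxy)-1,10-secogermacra-4,11(13)-dien-12,6-olide | COc1ccc(COCC[C@H](OC(C)=O)/C(CO[Si](C)(C)C(C)(C)C)=C\[C@H]2OC(=O)C(=C)[C@@H]2[C@H](OC(=O)C(C)=C)CC2(C)OCCO2)cc1 | intermediate
25 | (3S,4Z,6R,7R,8R)-3-acetoxy-15-(tert-butyldimethylsilyloxy)-8-(methacryloyloxy)-1-(4-methoxybenzyloxy)-10-oxo-1,10-secogermacra-4,11(13)-dien-12,6-olide | COc1ccc(COCC[C@H](OC(C)=O)/C(CO[Si](C)(C)C(C)(C)C)=C\[C@H]2OC(=O)C(=C)[C@@H]2[C@H](OC(=O)C(C)=C)CC(C)=O)cc1 | intermediate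
26 | (3S,4Z,6R,7R,8R)-3-acetoxy-15-(tert-butyldimethylsilyloxy)-1-hydroxy-8-(methacryloyloxy)-10-oxo-1,10-secogermacra-4,11(13)-dien-12,6-olide | OCC[C@H](OC(C)=O)/C(CO[Si](C)(C)C(C)(C)C)=C\[C@H]1OC(=O)C(=C)[C@@H]1[C@H](OC(=O)C(C)=C)CC(C)=O | intermediate
27 | C1 trifluoromethanesulfonate of 26 | O=S(=O)(OCC[C@H](OC(C)=O)/C(CO[Si](C)(C)C(C)(C)C)=C\[C@H]1OC(=O)C(=C)[C@@H]1[C@H](OC(=O)C(C)=C)CC(C)=O)C(F)(F)F | intermediate
28 | [(3S,4Z,6R,7R,8R)-3-acetoxy-15-(tert-butyldimethylsilyloxy)-8-(methacryloyloxy)-10-oxo-1,10-secogermacra-4,11(13)-dien-12,6-olid-1-yl]diphenylsulfonium trifluoromethanesulfonate | [O-]S(=O)(=O)C(F)(F)F.c1ccc(cc1)[S+](c1ccccc1)CC[C@H](OC(C)=O)/C(CO[Si](C)(C)C(C)(C)C)=C\[C@H]1OC(=O)C(=C)[C@@H]1[C@H](OC(=O)C(C)=C)CC(C)=O | intermediate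
29 | diphenylsulfonium ylide of 28 (carbanion at C1) | c1ccc(cc1)[S+](c1ccccc1)[CH-]C[C@H](OC(C)=O)/C(CO[Si](C)(C)C(C)(C)C)=C\[C@H]1OC(=O)C(=C)[C@@H]1[C@H](OC(=O)C(C)=C)CC(C)=O | intermediate
30 | (1S,10R)-betaine: ten-membered ring closed, C10 alkoxide, C1 diphenylsulfonio | C=C(C)C(=O)O[C@@H]1C[C@]([O-])(C)[C@@H]([S+](c3ccccc3)c3ccccc3)C[C@H](OC(C)=O)/C(CO[Si](C)(C)C(C)(C)C)=C\[C@H]2OC(=O)C(=C)[C@@H]21 | intermediate
31 | (1R,3S,4Z,6R,7R,8R,10R)-3-acetoxy-15-(tert-butyldimethylsilyloxy)-1,10-epoxy-8-(methacryloyloxy)germacra-4,11(13)-dien-12,6-olide | C=C(C)C(=O)O[C@@H]1C[C@@]2(C)O[C@@H]2C[C@H](OC(C)=O)/C(CO[Si](C)(C)C(C)(C)C)=C\[C@H]2OC(=O)C(=C)[C@@H]21 | intermediate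
32 | (1R,3S,4Z,6R,7R,8R,10R)-3-acetoxy-1,10-epoxy-15-hydroxy-8-(methacryloyloxy)germacra-4,11(13)-dien-12,6-olide | C=C(C)C(=O)O[C@@H]1C[C@@]2(C)O[C@@H]2C[C@H](OC(C)=O)/C(CO)=C\[C@H]2OC(=O)C(=C)[C@@H]21 | target

**Step count**

Total steps: 19. Longest linear sequence: 17 steps (steps 1, 2, 4–11 and 13–19, from 1 to 32).

**Steps most likely to fail**

1. Step 18 (ring-closing epoxidation). Ten-membered ring formation may be too slow, so that the ylide decomposes, adds to an acrylate unit or displaces the allylic acetate; the facial and trans/cis selectivity of oxirane formation may also be poor. Fallback by olefin metathesis and epoxidation, setting out from 26 and returning at 31: oxidation of 26 with Dess–Martin periodinane should give the keto aldehyde F1. Non-basic double methylenation (Zn, CH2Br2, TiCl4) should give the 1,10-dimethylidene seco compound F2. Ring-closing metathesis with the second-generation Grubbs catalyst at high dilution should give the (1(10)E)-cyclodecene F3 (a Z isomer, if formed, being isomerised photochemically). Epoxidation of this isolated, most electron-rich olefin with dimethyldioxirane from the outer face should give 31.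

2. Step 14 (Mitsunobu esterification). Substitution at the hindered C8 carbinol may be outrun by elimination towards C7 or by acyl transfer with retention. Fallback that reverses the sense of the allylation instead of inverting afterwards, setting out from 19 (with 21) and returning at 24: stannylation of 19 (Bu3SnSnBu3, Pd2(dba)3) should give the allylstannane F4. Its BF3·OEt2-promoted SE2′ addition to 21 through an open antiperiplanar transition state, again anti to the C6 substituent, should give the 7,8-syn (8R) alcohol F5. Acylation with methacrylic anhydride, Et3N and DMAP (retention) should give 24.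

3. Step 10 (Morita–Baylis–Hillman hydroxymethylation). Conjugate addition of the amine to the γ-substituted butenolide may be slow, and γ-deprotonation may erode the C6 configuration. Fallback by stannylation and cross-coupling, setting out from 15 and returning at 18: palladium-catalysed syn-hydrostannation of the ynoate (Bu3SnH, PdCl2(PPh3)2) with lactonisation in the flask should give the α-stannyl butenolide F6. Iododestannylation (I2) should give the 3-iodobutenolide F7. Stille coupling with Bu3SnCH2OH (Pd(PPh3)4, dioxane, 80 °C) should give 18.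

**Further compounds**

F1 | step 18 | (3S,4Z,6R,7R,8R)-3-acetoxy-15-(tert-butyldimethylsilyloxy)-8-(methacryloyloxy)-1,10-dioxo-1,10-secogermacra-4,11(13)-dien-12,6-olide | O=CC[C@H](OC(C)=O)/C(CO[Si](C)(C)C(C)(C)C)=C\[C@H]1OC(=O)C(=C)[C@@H]1[C@H](OC(=O)C(C)=C)CC(C)=O
F2 | step 18 | (3S,4Z,6R,7R,8R)-3-acetoxy-15-(tert-butyldimethylsilyloxy)-8-(methacryloyloxy)-1,10-dimethylidene-1,10-secogermacra-4,11(13)-dien-12,6-olide | C=CC[C@H](OC(C)=O)/C(CO[Si](C)(C)C(C)(C)C)=C\[C@H]1OC(=O)C(=C)[C@@H]1[C@H](OC(=O)C(C)=C)CC(C)=C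
F3 | step 18 | (1(10)E,3S,4Z,6R,7R,8R)-3-acetoxy-15-(tert-butyldimethylsilyloxy)-8-(methacryloyloxy)germacra-1(10),4,11(13)-trien-12,6-olide | C=C(C)C(=O)O[C@@H]1C/C(C)=C/C[C@H](OC(C)=O)/C(CO[Si](C)(C)C(C)(C)C)=C\[C@H]2OC(=O)C(=C)[C@@H]21
F4 | step 14 | (5R)-5-[(1Z,3S)-3-acetoxy-2-{[tert-butyl(dimethyl)silyl]oxymethyl}-5-[(4-methoxybenzyl)oxy]pent-1-en-1-yl]-3-[(tributylstannyl)methyl]furan-2(5H)-one | COc1ccc(COCC[C@H](OC(C)=O)/C(CO[Si](C)(C)C(C)(C)C)=C\[C@H]2OC(=O)C(C[Sn](CCCC)(CCCC)CCCC)=C2)cc1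
F5 | step 14 | (3S,4Z,6R,7R,8R)-3-acetoxy-15-(tert-butyldimethylsilyloxy)-10,10-(ethylenedioxy)-8-hydroxy-1-(4-methoxybenzyloxy)-1,10-secogermacra-4,11(13)-dien-12,6-olide | COc1ccc(COCC[C@H](OC(C)=O)/C(CO[Si](C)(C)C(C)(C)C)=C\[C@H]2OC(=O)C(=C)[C@@H]2[C@H](O)CC2(C)OCCO2)cc1
F6 | step 10 | (5R)-5-[(1Z,3S)-3-acetoxy-2-{[tert-butyl(dimethyl)silyl]oxymethyl}-5-[(4-methoxybenzyl)oxy]pent-1-en-1-yl]-3-(tributylstannyl)furan-2(5H)-one | COc1ccc(COCC[C@H](OC(C)=O)/C(CO[Si](C)(C)C(C)(C)C)=C\[C@H]2OC(=O)C([Sn](CCCC)(CCCC)CCCC)=C2)cc1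
F7 | step 10 | (5R)-5-[(1Z,3S)-3-acetoxy-2-{[tert-butyl(dimethyl)silyl]oxymethyl}-5-[(4-methoxybenzyl)oxy]pent-1-en-1-yl]-3-iodofuran-2(5H)-one | COc1ccc(COCC[C@H](OC(C)=O)/C(CO[Si](C)(C)C(C)(C)C)=C\[C@H]2OC(=O)C(I)=C2)cc1
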